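**Plan**
1. Retrosynthesis: the benzene ring of the 2-arylbenzofuran is cut at C4–C5, C6–C7 and C3a–C4, giving a (5-arylfuran-2-yl)ketene (from diazo ketone 27) and siloxyalkyne 20 on cyclohexene C3. The cyclohexene is then cut at C3–C4 and C5–C6 into 2'-hydroxychalcone 5 and (E)-dienyne 10.
2. Enabling feature: benzofuran C5 bears cyclohexene C3 and lies between the hydroxylated C4 and C6, with C7–H and the furan edge C3a–C7a completing the ring. A ketene C=O, the two carbons of an R–C≡C–OSi unit, the ketene CH and a furan C2=C3 bond supply exactly this array.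
3. Forward: Diels–Alder reaction closes the cyclohexene; the aryl ketone is parked as a silylated carbinol, because a free ketone cannot coexist with the lithium acetylide and peroxide used to make the siloxyalkyne. Photochemical benzannulation (20 + 27 → 32) then closes the benzofuran benzene ring, followed by desilylation, MOM capping, re-oxidation and MOM removal.
4. Stereochemistry: C3, C4 and C5 (3R,4R,5S, all-trans) are set together in the chiral-borate-promoted exo Diels–Alder reaction of the (E)-chalcone and (E)-diene. No later step touches them, and all-trans is also the thermodynamic arrangement at C4, the only epimerisable centre.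

Key step: step 14

Numbering used below: cyclohexene C1 carries the methyl group, C1=C2 is the double bond, C3 carries the alkyne (later the benzofuran), C4 the aroyl group or its carbinol, C5 the 2,4-dioxygenated aryl group. The benzofuran is numbered O1, C2, C3, C3a, C4–C7, C7a.
Assumption: the (S)-VANOL borate is taken to expose the chalcone face that leads to the (3R,4R,5S) adduct; the sense is assigned by analogy with related dienes, and the (R)-ligand would be used if the opposite sense were found.
Remark: the carbinol carbon made in step 8 is not controlled; both epimers are carried to step 17, where that centre is removed.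

**Step 1**
Reactants: 1 2,4-dihydroxyacetophenone
Product: 2 2-hydroxy-4-(methoxymethoxy)acetophenone
Conditions: MOMCl (1.1 equiv), K2CO3, acetone, 0 °C → rt
Reagents that add atoms: chloromethyl methyl ether, COCCl
Why: O-alkylation (MOM ether formation) should occur only at the 4-OH, because the 2-OH is hydrogen-bonded to the acetyl group and is much less nucleophilic under carbonate conditions.

**Step 2**
Reactants: 3 2,4-dihydroxybenzaldehyde
Product: 4 2,4-bis(methoxymethoxy)benzaldehyde
Conditions: MOMCl (2.5 equiv), iPr2NEt, CH2Cl2, 0 °C → rt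
Reagents that add atoms: chloromethyl methyl ether, COCCl
Why: exhaustive MOM ether formation with excess reagent and amine base also caps the hydrogen-bonded 2-OH, and the aldehyde is inert to these conditions.

**Step 3**
Reactants: 2 2-hydroxy-4-(methoxymethoxy)acetophenone; 4 2,4-bis(methoxymethoxy)benzaldehyde
Product: 5 (E)-2'-hydroxy-2,4,4'-tris(methoxymethoxy)chalcone
Conditions: KOH, EtOH–H2O, rt
Reagents that add atoms: none
Why: Claisen–Schmidt condensation of the methyl ketone enolate with the non-enolisable aldehyde, followed by E1cB dehydration, should give the (E)-enone; MOM ethers are stable to base.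

**Step 4**
Reactants: 6 3-bromo-1-(trimethylsilyl)prop-1-yne
Product: 7 diethyl [3-(trimethylsilyl)prop-2-yn-1-yl]phosphonate
Conditions: P(OEt)3, neat, 110 °C
Reagents that add atoms: triethyl phosphite, CCOP(OCC)OCC
Why: Michaelis–Arbuzov reaction of a reactive propargylic bromide, driven by loss of bromoethane.

**Step 5**
Reactants: 7 diethyl [3-(trimethylsilyl)prop-2-yn-1-yl]phosphonate; 8 methacrolein
Product: 10 (E)-trimethyl(5-methylhexa-3,5-dien-1-yn-1-yl)silane, via lithiated phosphonate 9 (not isolated)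
Conditions: LiN(SiMe3)2, THF, −78 °C; then 8, −78 → 0 °C
Reagents that add atoms: none
Why: Horner–Wadsworth–Emmons olefination; propargylic phosphonate anions add 1,2 to enals and give mainly the (E)-enyne, here the (E)-dienyne.

**Step 6**
Reactants: 5 (E)-2'-hydroxy-2,4,4'-tris(methoxymethoxy)chalcone; 10 (E)-dienyne
Product: 13 all-trans (3R,4R,5S) cycloadduct (2'-OH ketone; TMS-alkyne), via chalcone borate chelate 11 (not isolated), via cycloadduct borate 12 (not isolated)
Conditions: (S)-VANOL (1.2 equiv), BH3·THF, AcOH, THF, rt; then 5; then 10 (2 equiv), PhCF3, rt; aqueous work-up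
Reagents that add atoms: none
Why: asymmetric Diels–Alder reaction of a 2'-hydroxychalcone promoted by a chiral borate: the phenol binds boron and the chelated carbonyl lowers the LUMO; the alkynyl-bearing diene terminus bonds to the α-carbon and the CH2 terminus to the β-carbon (ortho/para rule); the (E)-alkene fixes C4/C5 trans; the exo approach favoured by the vaulted biaryl ligand places C3 trans to C4; and the ligand shields one enone face, so C3, C4 and C5 should arise as 3R,4R,5S.

**Step 7**
Reactants: 13 all-trans cycloadduct (2'-OH ketone; TMS-alkyne)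
Product: 14 2'-O-MOM ketone (TMS-alkyne)
Conditions: MOMCl, iPr2NEt, Bu4NI (cat.), CH2Cl2, 0 → 40 °C
Reagents that add atoms: chloromethyl methyl ether, COCCl
Why: MOM ether formation on the chelated 2'-OH removes the last acidic O–H; the amine base is too weak to disturb C4, which is in any case in its thermodynamic configuration.

**Step 8**
Reactants: 14 2'-O-MOM ketone (TMS-alkyne)
Product: 16 terminal alkyne carbinol, via TMS-alkynyl carbinol 15 (not isolated)
Conditions: NaBH4, THF–MeOH, 0 °C → rt; then K2CO3 (0.3 equiv), rt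
Reagents that add atoms: none
Why: hydride reduction of the aryl ketone, then methanolysis of the alkynyl C–Si bond in the same flask; the new carbinol centre is uncontrolled and is destroyed in step 17, while C3–C5 are untouched.

**Step 9**
Reactants: 16 terminal alkyne carbinol
Product: 17 carbinol triethylsilyl ether (terminal alkyne)
Conditions: Et3SiCl, imidazole, DMAP (cat.), DMF, rt
Reagents that add atoms: chlorotriethylsilane, CC[Si](Cl)(CC)CC
Why: silylation of the secondary benzylic alcohol under non-acidic conditions gives a base-stable ether and leaves the alkyne C–H free.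

**Step 10**
Reactants: 17 carbinol triethylsilyl ether (terminal alkyne)
Product: 20 C3 (triisopropylsilyloxy)ethynyl cyclohexene, via lithium acetylide 18 (not isolated), via lithium ynolate 19 (not isolated)
Conditions: n-BuLi, THF, −78 °C; LiOOt-Bu (from t-BuOOH and LiN(SiMe3)2), −78 → 0 °C; iPr3SiOTf, −78 → 0 °C; filtration through Et3N-deactivated silica
Reagents that add atoms: tert-butyl hydroperoxide, CC(C)(C)OO; triisopropylsilyl trifluoromethanesulfonate, CC(C)[Si](OS(=O)(=O)C(F)(F)F)(C(C)C)C(C)C
Why: oxidation of a lithium acetylide by lithium tert-butyl peroxide gives the ynolate, and O-silylation with the bulky silyl triflate gives the siloxyalkyne; with the ketone reduced and every hydroxyl capped, only ethers and silyl ethers face the organolithium.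

**Step 11**
Reactants: 21 1-(5-bromofuran-2-yl)ethanone; 22 3-hydroxyphenylboronic acid
Product: 23 1-[5-(3-hydroxyphenyl)furan-2-yl]ethanone
Conditions: Pd(PPh3)4 (3 mol %), Na2CO3, DME–H2O, 80 °C
Reagents that add atoms: none
Why: Suzuki–Miyaura coupling; the acyl-substituted 2-bromofuran undergoes oxidative addition readily and the free phenol is tolerated under carbonate conditions.

**Step 12**
Reactants: 23 1-[5-(3-hydroxyphenyl)furan-2-yl]ethanone
Product: 24 1-[5-(3-(methoxymethoxy)phenyl)furan-2-yl]ethanone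
Conditions: MOMCl, iPr2NEt, CH2Cl2, 0 °C → rt
Reagents that add atoms: chloromethyl methyl ether, COCCl
Why: MOM ether formation caps the phenol, which would otherwise be acylated by the ketene in step 14.

**Step 13**
Reactants: 24 1-[5-(3-(methoxymethoxy)phenyl)furan-2-yl]ethanone
Product: 27 2-diazo-1-[5-(3-(methoxymethoxy)phenyl)furan-2-yl]ethanone, via lithium enolate 25 (not isolated), via trifluoroacetyl diketone 26 (not isolated)
Conditions: LiN(SiMe3)2, THF, −78 °C; CF3CO2CH2CF3; cold 5% HCl wash; then MsN3, Et3N, H2O, MeCN, rt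
Reagents that add atoms: methanesulfonyl azide, CS(=O)(=O)N=[N+]=[N-]
Why: detrifluoroacetylative diazo transfer: Claisen trifluoroacetylation of the enolate activates the methyl group, and the sulfonyl azide then delivers N2 with loss of the trifluoroacetyl group.

**Step 14**
Reactants: 20 C3 (triisopropylsilyloxy)ethynyl cyclohexene; 27 furyl diazomethyl ketone
Product: 32 6-O-TIPS 4-hydroxybenzofuran adduct (carbinol TES ether; five MOM ethers), via furylketene 28 (not isolated), via cyclobutenone 29 (not isolated), via dienylketene 30 (not isolated), via cyclohexadienone 31 (not isolated)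
Conditions: hν (medium-pressure Hg lamp, Pyrex), ClCH2CH2Cl, 25 °C; then 80 °C
Reagents that add atoms: none
Why: Light expels N2 from 27 and the acyl carbene undergoes Wolff rearrangement, furan C2 migrating to the former diazo carbon (the later C7–C7a bond) to give ketene 28; the alkyne carbon bearing cyclohexene C3 attacks the ketene carbonyl carbon (C4–C5) and the silyloxy carbon closes onto the ketene CH (C6–C7) in a [2+2] cycloaddition to cyclobutenone 29. Warming opens 29 by a 4π electrocyclic reaction to dienylketene 30, and the benzene ring closes by 6π electrocyclisation of the ketene carbon onto furan C3 through the furan C2=C3 bond (C3a–C4), after which dienone 31 tautomerises to the C4 phenol. The closest known reaction type is the second-generation Danheiser benzannulation of heteroaryl diazo ketones with siloxyalkynes. No stereocentre is formed, and C3, C4 and C5 have no carbonyl-activated hydrogen and no labile bond under these neutral conditions, so they should pass through unchanged. The step needs regioselectivity, secured by the oxygen polarisation of the ynol ether and by the single free furan position beside the ketene-bearing carbon, and chemoselectivity for the ketene, secured because the partner holds only ethers, silyl ethers and one trisubstituted alkene.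

**Step 15**
Reactants: 32 6-O-TIPS 4-hydroxybenzofuran adduct
Product: 33 benzofuran-4,6-diol carbinol (five MOM ethers)
Conditions: Bu4NF (3 equiv), AcOH (3 equiv), THF, 0 °C → rt
Reagents that add atoms: none
Why: fluoride cleaves the aryl Si–O and alkyl Si–O bonds; acetic acid buffering keeps the electron-rich diol from forming air-sensitive phenoxides.

**Step 16**
Reactants: 33 benzofuran-4,6-diol carbinol
Product: 34 heptakis-MOM carbinol
Conditions: MOMCl (2.5 equiv), K2CO3, acetone, 0 → 40 °C
Reagents that add atoms: chloromethyl methyl ether, COCCl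
Why: carbonate deprotonates only the two phenols, so MOM ether formation should leave the hindered secondary alcohol free.

**Step 17**
Reactants: 34 heptakis-MOM carbinol
Product: 35 heptakis-MOM ketone
Conditions: Dess–Martin periodinane, pyridine, CH2Cl2, 0 °C → rt
Reagents that add atoms: none
Why: Dess–Martin oxidation of the secondary benzylic alcohol restores the aryl ketone; every phenol is capped, and C4 keeps its all-trans (thermodynamic) configuration under the buffered conditions.

**Step 18**
Reactants: 35 heptakis-MOM ketone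
Product: 36 CNP0221531.1
Conditions: HCl (3 M aq.)–MeOH, 40 °C
Reagents that add atoms: none
Why: acid-catalysed acetal exchange with methanol removes all seven MOM ethers; the all-equatorial arrangement at C3–C5 is the stable one, so no epimerisation is expected.

**Compound list**
1 | 2,4-dihydroxyacetophenone | CC(=O)c1ccc(O)cc1O | starting material
2 | 1-[2-hydroxy-4-(methoxymethoxy)phenyl]ethan-1-one | CC(=O)c1ccc(OCOC)cc1O | intermediate
3 | 2,4-dihydroxybenzaldehyde | O=Cc1ccc(O)cc1O | starting material
4 | 2,4-bis(methoxymethoxy)benzaldehyde | O=Cc1ccc(OCOC)cc1OCOC | intermediate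
5 | (E)-3-[2,4-bis(methoxymethoxy)phenyl]-1-[2-hydroxy-4-(methoxymethoxy)phenyl]prop-2-en-1-one | O=C(/C=C/c1ccc(OCOC)cc1OCOC)c1ccc(OCOC)cc1O | intermediate
6 | 3-bromo-1-(trimethylsilyl)prop-1-yne | BrCC#C[Si](C)(C)C | starting material
7 | diethyl [3-(trimethylsilyl)prop-2-yn-1-yl]phosphonate | CCOP(=O)(CC#C[Si](C)(C)C)OCC | intermediate
8 | methacrolein (2-methylprop-2-enal) | CC(=C)C=O | starting material
9 | lithium salt of 7, carbanion on the carbon next to phosphorus | CCOP(=O)([CH-]C#C[Si](C)(C)C)OCC.[Li+] | intermediate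
10 | (E)-trimethyl(5-methylhexa-3,5-dien-1-yn-1-yl)silane | CC(=C)/C=C/C#C[Si](C)(C)C | intermediate
11 | (S)-VANOL borate of chalcone 5 (boron on the 2'-oxygen, carbonyl chelated) | O=C(/C=C/c1ccc(OCOC)cc1OCOC)c1ccc(OCOC)cc1OB1Oc2c(-c3c(O1)c4ccccc4cc3-c3ccccc3)c(-c3ccccc3)cc3ccccc23 | intermediate
12 | (S)-VANOL borate of cycloadduct 13 (boron on the 2'-oxygen) | CC1=C[C@@H](C#C[Si](C)(C)C)[C@H](C(=O)c2ccc(OCOC)cc2OB2Oc3c(-c4c(O2)c5ccccc5cc4-c4ccccc4)c(-c4ccccc4)cc4ccccc34)[C@@H](c2ccc(OCOC)cc2OCOC)C1 | intermediate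
13 | (3R,4R,5S) all-trans cyclohexene: 1-methyl, 3-[(trimethylsilyl)ethynyl], 4-[2-hydroxy-4-(methoxymethoxy)benzoyl], 5-[2,4-bis(methoxymethoxy)phenyl] | CC1=C[C@@H](C#C[Si](C)(C)C)[C@H](C(=O)c2ccc(OCOC)cc2O)[C@@H](c2ccc(OCOC)cc2OCOC)C1 | intermediate
14 | (3R,4R,5S) all-trans cyclohexene: 1-methyl, 3-[(trimethylsilyl)ethynyl], 4-[2,4-bis(methoxymethoxy)benzoyl], 5-[2,4-bis(methoxymethoxy)phenyl] | CC1=C[C@@H](C#C[Si](C)(C)C)[C@H](C(=O)c2ccc(OCOC)cc2OCOC)[C@@H](c2ccc(OCOC)cc2OCOC)C1 | intermediate
15 | carbinol from 14 (aryl ketone reduced to CH(OH), either epimer), TMS-alkyne retained, (3R,4R,5S) | CC1=C[C@@H](C#C[Si](C)(C)C)[C@H](C(O)c2ccc(OCOC)cc2OCOC)[C@@H](c2ccc(OCOC)cc2OCOC)C1 | intermediate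
16 | (3R,4R,5S) all-trans cyclohexene: 1-methyl, 3-ethynyl, 4-[hydroxy(2,4-bis(methoxymethoxy)phenyl)methyl] (either carbinol epimer), 5-[2,4-bis(methoxymethoxy)phenyl] | CC1=C[C@@H](C#C)[C@H](C(O)c2ccc(OCOC)cc2OCOC)[C@@H](c2ccc(OCOC)cc2OCOC)C1 | intermediate
17 | triethylsilyl ether of 16 | CC1=C[C@@H](C#C)[C@H](C(O[Si](CC)(CC)CC)c2ccc(OCOC)cc2OCOC)[C@@H](c2ccc(OCOC)cc2OCOC)C1 | intermediate
18 | lithium acetylide of 17 | CC1=C[C@@H](C#[C-])[C@H](C(O[Si](CC)(CC)CC)c2ccc(OCOC)cc2OCOC)[C@@H](c2ccc(OCOC)cc2OCOC)C1.[Li+] | intermediate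
19 | lithium ynolate (C3–C≡C–OLi) derived from 18 | CC1=C[C@@H](C#C[O-])[C@H](C(O[Si](CC)(CC)CC)c2ccc(OCOC)cc2OCOC)[C@@H](c2ccc(OCOC)cc2OCOC)C1.[Li+] | intermediate
20 | (3R,4R,5S) all-trans cyclohexene: 1-methyl, 3-[(triisopropylsilyloxy)ethynyl], 4-[(triethylsilyloxy)(2,4-bis(methoxymethoxy)phenyl)methyl], 5-[2,4-bis(methoxymethoxy)phenyl] | CC1=C[C@@H](C#CO[Si](C(C)C)(C(C)C)C(C)C)[C@H](C(O[Si](CC)(CC)CC)c2ccc(OCOC)cc2OCOC)[C@@H](c2ccc(OCOC)cc2OCOC)C1 | intermediate
21 | 1-(5-bromofuran-2-yl)ethanone | CC(=O)c1ccc(Br)o1 | starting material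
22 | 3-hydroxyphenylboronic acid | OB(O)c1cccc(O)c1 | starting material
23 | 1-[5-(3-hydroxyphenyl)furan-2-yl]ethanone | CC(=O)c1ccc(-c2cccc(O)c2)o1 | intermediate
24 | 1-[5-(3-(methoxymethoxy)phenyl)furan-2-yl]ethanone | CC(=O)c1ccc(-c2cccc(OCOC)c2)o1 | intermediate
25 | lithium enolate of 24 | C=C([O-])c1ccc(-c2cccc(OCOC)c2)o1.[Li+] | intermediate
26 | 4,4,4-trifluoro-1-[5-(3-(methoxymethoxy)phenyl)furan-2-yl]butane-1,3-dione | O=C(CC(=O)C(F)(F)F)c1ccc(-c2cccc(OCOC)c2)o1 | intermediate
27 | 2-diazo-1-[5-(3-(methoxymethoxy)phenyl)furan-2-yl]ethanone | [N-]=[N+]=CC(=O)c1ccc(-c2cccc(OCOC)c2)o1 | intermediate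
28 | [5-(3-(methoxymethoxy)phenyl)furan-2-yl]ketene | O=C=Cc1ccc(-c2cccc(OCOC)c2)o1 | intermediate
29 | cyclobutenone: 2-(cyclohexen-3-yl), 3-(triisopropylsilyloxy), 4-(5-arylfuran-2-yl)cyclobut-2-en-1-one (C4 of the four-membered ring undefined), cyclohexene (3R,4R,5S) | CC1=C[C@@H](C2=C(O[Si](C(C)C)(C(C)C)C(C)C)C(c3ccc(-c4cccc(OCOC)c4)o3)C2=O)[C@H](C(O[Si](CC)(CC)CC)c2ccc(OCOC)cc2OCOC)[C@@H](c2ccc(OCOC)cc2OCOC)C1 | intermediate
30 | (E)-dienylketene: ketene carbon bears the cyclohexen-3-yl group, then C(OTIPS)=CH–(5-arylfuran-2-yl) with furyl cis to the ketene-bearing carbon | CC1=C[C@@H](C(=C=O)/C(O[Si](C(C)C)(C(C)C)C(C)C)=C\c2ccc(-c3cccc(OCOC)c3)o2)[C@H](C(O[Si](CC)(CC)CC)c2ccc(OCOC)cc2OCOC)[C@@H](c2ccc(OCOC)cc2OCOC)C1 | intermediate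
31 | 3aH-benzofuran-4-one tautomer of 32 (C3a sp3, C5=C6 and C7=C7a double bonds) | CC1=C[C@@H](C2=C(O[Si](C(C)C)(C(C)C)C(C)C)C=C3OC(c4cccc(OCOC)c4)=CC3C2=O)[C@H](C(O[Si](CC)(CC)CC)c2ccc(OCOC)cc2OCOC)[C@@H](c2ccc(OCOC)cc2OCOC)C1 | intermediate
32 | (3R,4R,5S) cyclohexene bearing at C3 the 4-hydroxy-2-[3-(methoxymethoxy)phenyl]-6-(triisopropylsilyloxy)benzofuran-5-yl group; C4 carbinol TES ether; aryl MOM ethers | CC1=C[C@@H](c2c(O[Si](C(C)C)(C(C)C)C(C)C)cc3oc(-c4cccc(OCOC)c4)cc3c2O)[C@H](C(O[Si](CC)(CC)CC)c2ccc(OCOC)cc2OCOC)[C@@H](c2ccc(OCOC)cc2OCOC)C1 | intermediate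
33 | as 32 with benzofuran 4,6-diol and free C4 carbinol | CC1=C[C@@H](c2c(O)cc3oc(-c4cccc(OCOC)c4)cc3c2O)[C@H](C(O)c2ccc(OCOC)cc2OCOC)[C@@H](c2ccc(OCOC)cc2OCOC)C1 | intermediate
34 | as 33 with benzofuran 4,6-bis(methoxymethoxy), free C4 carbinol | CC1=C[C@@H](c2c(OCOC)cc3oc(-c4cccc(OCOC)c4)cc3c2OCOC)[C@H](C(O)c2ccc(OCOC)cc2OCOC)[C@@H](c2ccc(OCOC)cc2OCOC)C1 | intermediate
35 | heptakis(methoxymethyl) ether of the target (C4 aroyl restored), (3R,4R,5S) | CC1=C[C@@H](c2c(OCOC)cc3oc(-c4cccc(OCOC)c4)cc3c2OCOC)[C@H](C(=O)c2ccc(OCOC)cc2OCOC)[C@@H](c2ccc(OCOC)cc2OCOC)C1 | intermediate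
36 | CNP0221531.1: (3R,4R,5S) all-trans 1-methylcyclohexene with 3-[4,6-dihydroxy-2-(3-hydroxyphenyl)benzofuran-5-yl], 4-(2,4-dihydroxybenzoyl), 5-(2,4-dihydroxyphenyl) | CC1=C[C@@H](c2c(O)cc3oc(-c4cccc(O)c4)cc3c2O)[C@H](C(=O)c2ccc(O)cc2O)[C@@H](c2ccc(O)cc2O)C1 | target

**Totals**
Total step count: 18.
Longest linear sequence: 12 steps (1 → 2 → 5 → 13 → 14 → 16 → 17 → 20 → 32 → 33 → 34 → 35 → 36; steps 1, 3, 6, 7, 8, 9, 10, 14, 15, 16, 17, 18).

**Steps most likely to fail**

Step 6. The diene may approach with the aroyl group endo, giving the C3 epimer, or with weak facial discrimination, since with a slim alkynyl substituent the exo preference rests on the ligand alone.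

Step 14. The ketene may be lost to dimerisation or to acylation of the product phenol before it meets the hindered siloxyalkyne, and the 2-arylbenzofuran chromophore may degrade on long irradiation. The fallback sets out from 27 and returns at ketene 28. Wolff rearrangement of 27 in the dark with AgO2CPh/Et3N in aqueous dioxane gives the (5-arylfuran-2-yl)acetic acid F1. 1-Chloro-N,N,2-trimethylprop-1-en-1-amine in CH2Cl2 gives the acid chloride F2 without free HCl. Slow addition of Et3N to F2 and 20 in toluene generates ketene 28 by dehydrochlorination at low stationary concentration, and heating to 80–110 °C completes 29 → 30 → 31 → 32.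

Step 10. Oxygen transfer from the peroxide to the hindered acetylide may stall, lithiation ortho to the MOM ethers may compete, and the siloxyalkyne may hydrolyse during isolation. The fallback sets out from 17 and returns at ynolate 19. [Hydroxy(tosyloxy)iodo]benzene (CH2Cl2, molecular sieves) converts 17 into the alkynyl(phenyl)iodonium tosylate F3. CuOTf (cat.) in MeCN collapses this to the alkynyl tosylate F4 with loss of iodobenzene. MeLi (THF, −78 °C) attacks sulfur and releases lithium ynolate 19, which is silylated with iPr3SiOTf as in step 10.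

**Further compounds**
F1 | step 14 | 2-[5-(3-(methoxymethoxy)phenyl)furan-2-yl]acetic acid | OC(=O)Cc1ccc(-c2cccc(OCOC)c2)o1
F2 | step 14 | 2-[5-(3-(methoxymethoxy)phenyl)furan-2-yl]acetyl chloride | O=C(Cl)Cc1ccc(-c2cccc(OCOC)c2)o1
F3 | step 10 | alkynyl(phenyl)iodonium tosylate of 17 (C3–C≡C–I+Ph, tosylate counter-ion) | CC1=C[C@@H](C#C[I+]c2ccccc2)[C@H](C(O[Si](CC)(CC)CC)c2ccc(OCOC)cc2OCOC)[C@@H](c2ccc(OCOC)cc2OCOC)C1.Cc1ccc(S(=O)(=O)[O-])cc1
F4 | step 10 | alkynyl tosylate of 17 (C3–C≡C–OTs) | CC1=C[C@@H](C#COS(=O)(=O)c2ccc(C)cc2)[C@H](C(O[Si](CC)(CC)CC)c2ccc(OCOC)cc2OCOC)[C@@H](c2ccc(OCOC)cc2OCOC)C1
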